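(The constants stand for no real mixture; the rest is arithmetic.)

At early times a small catalyst charge meets a large charge of starting material, 25.0 to one, so each catalyst must go round many times and you may count by the round.

starting material 5.0 mM; reagent 4.75 mM; free catalyst 0.20 mM

    starting material + free catalyst → catalyst intermediate A (k1 = 160 /M/s)
    reagent + catalyst intermediate A ⇌ catalyst intermediate B (K2 = 1200 /M, k2 = 190 /M/s)
    catalyst intermediate B → by-product + catalyst intermediate C (k3 = 0.31 /s)
    catalyst intermediate C ⇌ free catalyst + product (K4 = 0.20 M, k4 = 1.1 /s)
    free catalyst ⇌ dormant form (K5 = 1.3, k5 = 0.043 /s)
    free catalyst + by-product ⇌ idle complex (K6 = 3600 /M, k6 = 7.0 /M/s)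

- what is said of by-product includes idle complex
- charge of starting material (flask): 5.0 mM

- the form that holds most of the catalyst when 20% of the starting material are converted (idle complex / free catalyst / catalyst intermediate A / catalyst intermediate B / catalyst intermediate C / dormant form)
- its share of the catalyst then
- factor on the rate of making product when 20% of the starting material are converted if free catalyst is charged twice over
- factor on the rate when 20% of the starting material are converted if free catalyst is charged at 2.0 mM instead

Take the point asked about, the mark: about 4.00 mM starting material and 3.75 mM reagent stand there. Now ask which constants you must know well. The rate of making product is the working catalyst divided by the seconds one round takes, and those seconds are a sum of stays: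

free catalyst, waiting for starting material: 1.56 s
intermediate A, returns from B included: 2.12 s
intermediate B: 3.23 s
intermediate C: 0.909 s

A constant matters as far as its term weighs. So k3 comes first: it sets the stay of B and, through the returns from B, part of the stay of A, so a value a tenth too low lengthens the sum by 0.438 s. K4 hardly matters, since free catalyst returns to C at about 0.00550 /s but leaves for A at 0.641 /s. Loss to the dormant form, at 0.043 /s, outweighs loss to the idle complex, at about 0.00700 /s, so I leave the idle complex out.

Now the number:

round time = 7.82 s

Call this the round time, the seconds working catalyst needs per round at the concentrations of the moment.

The mark comes near 39.1 s. Free catalyst is 20.0% of the working pool, so the dormant form climbs towards 20.6% at 0.0417 /s and reaches 16.6%. That leaves 83.4% working: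

rate = 0.0213 mM/s; intermediate B = 34.4% of the catalyst

Twice the catalyst halves the time to the mark, giving a factor of 2.12. Counting by the round needs several rounds before the mark: the flask as charged has made 5.00 rounds there, but the 2.0 mM flask reaches the mark after 0.500 of a round, so I expect far less than ten times and commit to no figure.

The forecast named catalyst intermediate B at 33%, with factors 2.15 and 1.6, holding that “20% conversion is just the stoichiometric burst”.

The simulation gives catalyst intermediate B at 34.1%, with factors 2.18 and 1.59.

With 82.0% of the catalyst working, the round time gives 0.0210 mM/s; the flask read 0.0213 mM/s. In the flask with twice the reagent, the round shortens to 6.63 s, a factor of 1.18, and that flask gave 1.16. In the flask as charged, step 3 was turning over at 40.0 s while intermediate B held 33.8% of the catalyst and 79.4% of the starting material stood. At 510 s the idle complex held 70.1% of the catalyst, and the rate was 0.073 of its value at the mark.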